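**Strategy.** The target is the endo Diels–Alder adduct of methyl trans-communate and a β-caryophyllene-derived enal, so the route rests on a de novo labdane synthesis. Its key step is a thermal intramolecular Diels–Alder reaction of an acyclic trienone: the (Z)-2-methyl-2-enoate (C4=C5) adds to the (E)-diene (C10=C1–C2=C3), closing rings A and B together, forming C3–C4 and C5–C10 and setting C4, C5 and C10 from the single C9 stereocentre. It exploits the quaternary C4 (CH3, CO2H) flanked by the C3 methylene and the ring-fusion carbons of the decalin. The precursor is assembled by Evans alkylation and Fukuyama coupling; hydrogenation, allylic oxidation, double methylenation, a late intermolecular Diels–Alder reaction, oxidation and ester cleavage finish.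

Key step: step 9

Remark (numbering and assumption): the diterpene half uses labdane numbers (C1–C20) from the acyclic stage on; the sesquiterpene half uses primed caryophyllane numbers (C4′ carries the carboxyl carbon, C5′ is its olefinic partner). The Still–Gennari propionate reagent of step 6 and aldehyde 10 are taken as catalogue compounds.

**Step 1**
Reactants: 1 but-3-yn-1-ol
Product: 3 (3E)-3-methylhexa-3,5-dien-1-ol, via alkenylalane 2 (not isolated)
Conditions: Me3Al (3 equiv), Cp2ZrCl2 (0.25 equiv), CH2Cl2, 0 °C to rt; then vinyl bromide, ZnCl2, Pd(PPh3)4 (3 mol%), THF, rt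
Reagents that add atoms: trimethylaluminium C[Al](C)C (CH3 of 3, Al of 2); vinyl bromide C=CBr
Why: Negishi carboalumination adds CH3 and Al syn across the alkyne with CH3 on the internal carbon, and Negishi cross-coupling of the alkenylalane with vinyl bromide proceeds with retention, so the chain is trans to the new vinyl group and the methyl is "inside" the diene.

**Step 2**
Reactants: 3 (3E)-3-methylhexa-3,5-dien-1-ol
Product: 4 (3E)-3-methylhexa-3,5-dienoic acid
Conditions: TEMPO (0.2 equiv), PhI(OAc)2 (2.2 equiv), MeCN/H2O, rt
Reagents that add atoms: water O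
Why: TEMPO/PhI(OAc)2 oxidation takes the primary alcohol through the aldehyde hydrate to the acid under near-neutral conditions that should leave the skipped diene unconjugated.

**Step 3**
Reactants: 4 (3E)-3-methylhexa-3,5-dienoic acid; 5 (R)-4-benzyl-1,3-oxazolidin-2-one
Product: 7 (4R)-4-benzyl-3-[(3E)-3-methylhexa-3,5-dienoyl]-1,3-oxazolidin-2-one, via mixed pivalic anhydride 6 (not isolated)
Conditions: PivCl, Et3N, THF, −20 °C; then lithiated 5 (n-BuLi, THF, −78 °C), −78 to 0 °C
Reagents that add atoms: pivaloyl chloride CC(C)(C)C(=O)Cl (in 6 only)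
Why: Mixed-anhydride N-acylation of the Evans oxazolidinone at low temperature should attach the auxiliary without moving the β,γ-double bond.

**Step 4**
Reactants: 7 (4R)-4-benzyl-3-[(3E)-3-methylhexa-3,5-dienoyl]-1,3-oxazolidin-2-one
Product: 8 (4R)-4-benzyl-3-[(2R,3E)-3-methyl-2-(3-methylbut-2-en-1-yl)hexa-3,5-dienoyl]-1,3-oxazolidin-2-one
Conditions: NaHMDS, THF, −78 °C; prenyl bromide, −78 to −45 °C
Reagents that add atoms: 1-bromo-3-methylbut-2-ene (prenyl bromide) CC(C)=CCBr
Why: Evans asymmetric alkylation: the chelated Z-configured extended sodium enolate should be alkylated at the α-carbon on the face opposite the benzyl group, which sets the future C9 as (2R) and adds C11–C14/C16.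

**Step 5**
Reactants: 8 (alkylated imide)
Product: 9 S-ethyl (2R,3E)-3-methyl-2-(3-methylbut-2-en-1-yl)hexa-3,5-dienethioate
Conditions: EtSH, n-BuLi, THF, 0 °C
Reagents that add atoms: ethanethiol CCS
Why: Evans transthioesterification: the weakly basic thiolate attacks the exocyclic imide carbonyl, which should release the auxiliary without epimerising the α-stereocentre.

**Step 6**
Reactants: 10 3-[(tert-butyldimethylsilyl)oxy]propanal
Product: 11 methyl (2Z)-5-[(tert-butyldimethylsilyl)oxy]-2-methylpent-2-enoate
Conditions: methyl 2-[bis(2,2,2-trifluoroethoxy)phosphoryl]propanoate, KHMDS, 18-crown-6, THF, −78 °C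
Reagents that add atoms: methyl 2-[bis(2,2,2-trifluoroethoxy)phosphoryl]propanoate COC(=O)C(C)P(=O)(OCC(F)(F)F)OCC(F)(F)F
Why: Still–Gennari olefination (electron-poor phosphonate, dissociated potassium base) should give the (Z)-2-methyl-2-enoate under kinetic control, which fixes the dienophile geometry (C4=C5).

**Step 7**
Reactants: 11 methyl (2Z)-5-[(tert-butyldimethylsilyl)oxy]-2-methylpent-2-enoate
Product: 12 methyl (2Z)-5-bromo-2-methylpent-2-enoate
Conditions: Ph3PBr2, CH2Cl2, rt
Reagents that add atoms: triphenylphosphine dibromide BrP(Br)(c1ccccc1)(c1ccccc1)c1ccccc1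
Why: Triphenylphosphine dibromide converts the primary silyl ether directly into the bromide (oxyphosphonium formation, then SN2 by bromide) without touching the Z-enoate.

**Step 8**
Reactants: 12 methyl (2Z)-5-bromo-2-methylpent-2-enoate; 9 S-ethyl thioester
Product: 14 methyl (2Z,7R,8E)-2,8-dimethyl-7-(3-methylbut-2-en-1-yl)-6-oxoundeca-2,8,10-trienoate, via organozinc bromide 13 (not isolated)
Conditions: 12, Zn dust (TMSCl/1,2-dibromoethane-activated), LiCl, THF, 50 °C; then 9, PdCl2(PPh3)2 (5 mol%), toluene, rt
Reagents that add atoms: zinc [Zn] (in 13 only)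
Why: Fukuyama coupling (palladium-catalysed acylation of an ester-tolerant alkylzinc by the thioester) forms the C7–C8 ketone under neutral conditions that should spare the enolisable C9 centre and both olefin geometries.

**Step 9**
Reactants: 14 trienone
Product: 15 methyl 8-oxo-15,17-dinorlabda-1,12-dien-19-oate (trans-decalin; 4β-CO2Me, 4α-CH3, 5α-H, 9α-H, 10β-CH3)
Conditions: toluene (0.01 M), BHT, silanised sealed tube, 175 °C
Reagents that add atoms: none
Why: A concerted, suprafacial thermal [4+2] cycloaddition joins the diene terminus C3 to the ester-bearing C4 and the methyl-bearing terminus C10 to C5; the closest known reaction type is the type 1 intramolecular Diels–Alder reaction of deca-2,7,9-trienoates, including cases with a fully substituted diene terminus that deliver angular methyl groups. Ring A closes as the cycloaddition ring itself (a cyclohexene keeping C1=C2) and ring B closes as the six-membered carbocycle spanned by the four-atom tether C6–C9, fused to ring A at C5–C10. C4 is set relative to C5 by the Z geometry of the dienophile (CO2Me cis to C6, so axial and syn to the C10 methyl; CH3 equatorial), C10 relative to C5 by the E diene (CH3 inside) reacting through the anti, tether-exo transition state that gives the trans ring fusion, and the absolute sense of all three by C9, whose prenyl group lies equatorial in the chair-like tether. The step therefore needs π-facial selectivity towards C9, secured by that equatorial preference next to the sp2 C8, and anti over syn selectivity, expected because the Z-ester is twisted out of conjugation by C6 (little endo stabilisation) and would have to lie under the diene together with the tether in the syn mode, whereas the anti mode places only H5 and the small C4 methyl there; this second selectivity is the least secure element. Chemoselectivity is secured because the isolated prenyl olefin is no dienophile, its Cope shift with the diene is thermodynamically uphill, and the non-conjugated C8 ketone should leave C9 untouched under strictly neutral, radical-inhibited conditions.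

**Step 10**
Reactants: 15 methyl 8-oxo-15,17-dinorlabda-1,12-dien-19-oate
Product: 16 methyl 8-oxo-15,17-dinorlabd-12-en-19-oate
Conditions: H2 (3 atm), RhCl(PPh3)3 (10 mol%), benzene/EtOH, rt
Reagents that add atoms: none
Why: Homogeneous hydrogenation with Wilkinson's catalyst should reduce the cis-disubstituted C1=C2 bond much faster than the trisubstituted prenyl olefin and leave the ketone alone.

**Step 11**
Reactants: 16 methyl 8-oxo-15,17-dinorlabd-12-en-19-oate
Product: 18 methyl (12E)-8,14-dioxo-15,17-dinorlabd-12-en-19-oate, via allylic alcohol 17 (not isolated)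
Conditions: SeO2 (0.5 equiv), t-BuOOH, CH2Cl2, rt; then MnO2, CH2Cl2, rt
Reagents that add atoms: selenium dioxide O=[Se]=O (catalytic oxygen carrier); tert-butyl hydroperoxide CC(C)(C)OO
Why: Sharpless-type SeO2/t-BuOOH allylic oxidation (ene reaction, then [2,3]-shift) attacks the (E)-methyl of the prenyl group, and MnO2 takes the allylic alcohol on to the (E)-enal, which fixes the 12E geometry while the ring ketone stays inert at room temperature.

**Step 12**
Reactants: 18 methyl (12E)-8,14-dioxo-15,17-dinorlabd-12-en-19-oate
Product: 19 methyl trans-communate, methyl (12E)-labda-8(17),12,14-trien-19-oate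
Conditions: Ph3PCH3Br (6 equiv), KHMDS, THF, −78 °C to 50 °C
Reagents that add atoms: methyltriphenylphosphonium bromide C[P+](c1ccccc1)(c1ccccc1)c1ccccc1.[Br-]
Why: Double Wittig methylenation converts the enal into the terminal diene and the hindered C8 ketone into the exocyclic methylene; if C9 epimerises via the enolate it should return to the more stable equatorial (natural) configuration.

**Step 13**
Reactants: 20 (−)-β-caryophyllene
Product: 23 [(1R,4Z,9S)-11,11-dimethyl-8-methylidenebicyclo[7.2.0]undec-4-en-4-yl]methanol, via allylpotassium 21 (not isolated), via allylboronate 22 (not isolated)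
Conditions: n-BuLi, KOt-Bu, THF, −78 to −50 °C; FB(OMe)2·OEt2, −78 °C; then H2O2, NaOH, 0 °C
Reagents that add atoms: fluorodimethoxyborane COB(F)OC (in 22 only); hydrogen peroxide OO
Why: Schlosser allyl alcohol synthesis: the superbase should deprotonate the allylic methyl group fastest, the allylpotassium is configurationally stable at low temperature, and borylation at the CH2 terminus followed by oxidation gives the primary alcohol with the trans ring olefin retained (the descriptor becomes Z only because CH2OH outranks the ring CH2).

**Step 14**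
Reactants: 23 allylic alcohol
Product: 24 (1R,4Z,9S)-11,11-dimethyl-8-methylidenebicyclo[7.2.0]undec-4-ene-4-carbaldehyde
Conditions: MnO2, CH2Cl2, rt
Reagents that add atoms: none
Why: MnO2 oxidation of the allylic alcohol is neutral and should give the enal without isomerising the strained trans ring olefin.

**Step 15**
Reactants: 19 methyl trans-communate; 24 caryophyllene enal
Product: 25 Diels–Alder adduct (target skeleton with C19 methyl ester and C4′ carbaldehyde)
Conditions: 24 (2 equiv), toluene (2 M), BHT, 120 °C, sealed tube
Reagents that add atoms: none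
Why: Normal-demand intermolecular Diels–Alder reaction of a strain-activated enal: the unsubstituted diene terminus C15 bonds to the β-carbon C5′ ("ortho" rule of the 1-alkyl diene, also the less hindered pairing), the formyl group is endo (cis to C11 at C12), and the diene adds to the exposed outer face of the trans-cyclononene that peracids also attack in β-caryophyllene, which together set C12, C4′ and C5′ as in the target.

**Step 16**
Reactants: 25 Diels–Alder adduct aldehyde
Product: 26 C19 methyl ester, C4′ carboxylic acid
Conditions: NaClO2, NaH2PO4, 2-methyl-2-butene, t-BuOH/H2O, rt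
Reagents that add atoms: sodium chlorite [Na+].[O-]Cl=O
Why: Pinnick oxidation converts the hindered neopentyl aldehyde into the acid while 2-methyl-2-butene scavenges HOCl, so the three olefins should survive.

**Step 17**
Reactants: 26 mono methyl ester
Product: 27 CNP0330729.1 (target diacid)
Conditions: EtSNa (10 equiv), DMF, 100 °C; then aq. HCl
Reagents that add atoms: none
Why: SN2 demethylation by thiolate at the O-methyl carbon cleaves the hindered axial C19 ester where acyl attack would fail, and should affect neither olefins nor stereocentres.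

**Compound list**

1 | but-3-yn-1-ol | C#CCCO | starting material
2 | alkenylalane: (E)-configured dimethylalumanyl alkene with O-dimethylalumanyl alkoxide | C[Al](C)/C=C(\C)CCO[Al](C)C | intermediate
3 | (3E)-3-methylhexa-3,5-dien-1-ol | C=C/C=C(\C)CCO | intermediate
4 | (3E)-3-methylhexa-3,5-dienoic acid | C=C/C=C(\C)CC(=O)O | intermediate
5 | (R)-4-benzyl-1,3-oxazolidin-2-one | O=C1N[C@H](Cc2ccccc2)CO1 | starting material
6 | (3E)-3-methylhexa-3,5-dienoic pivalic anhydride | C=C/C=C(\C)CC(=O)OC(=O)C(C)(C)C | intermediate
7 | (4R)-4-benzyl-3-[(3E)-3-methylhexa-3,5-dienoyl]-1,3-oxazolidin-2-one | C=C/C=C(\C)CC(=O)N1[C@H](Cc2ccccc2)COC1=O | intermediate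
8 | (4R)-4-benzyl-3-[(2R,3E)-3-methyl-2-(3-methylbut-2-en-1-yl)hexa-3,5-dienoyl]-1,3-oxazolidin-2-one | CC(C)=CC[C@H](/C(C)=C/C=C)C(=O)N1[C@H](Cc2ccccc2)COC1=O | intermediate
9 | S-ethyl (2R,3E)-3-methyl-2-(3-methylbut-2-en-1-yl)hexa-3,5-dienethioate | CC(C)=CC[C@H](/C(C)=C/C=C)C(=O)SCC | intermediate
10 | 3-[(tert-butyldimethylsilyl)oxy]propanal | O=CCCO[Si](C)(C)C(C)(C)C | starting material
11 | methyl (2Z)-5-[(tert-butyldimethylsilyl)oxy]-2-methylpent-2-enoate | COC(=O)/C(C)=C\CCO[Si](C)(C)C(C)(C)C | intermediate
12 | methyl (2Z)-5-bromo-2-methylpent-2-enoate | COC(=O)/C(C)=C\CCBr | intermediate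
13 | [(3Z)-5-methoxy-4-methyl-5-oxopent-3-en-1-yl]zinc bromide | COC(=O)/C(C)=C\CC[Zn]Br | intermediate
14 | methyl (2Z,7R,8E)-2,8-dimethyl-7-(3-methylbut-2-en-1-yl)-6-oxoundeca-2,8,10-trienoate | CC(C)=CC[C@H](/C(C)=C/C=C)C(=O)CC/C=C(/C)C(=O)OC | intermediate
15 | methyl 8-oxo-15,17-dinorlabda-1,12-dien-19-oate (4β-CO2Me, 5α-H, 9α-H, 10β-CH3) | CC(C)=CC[C@H]1C(=O)CC[C@@H]2[C@]1(C)C=CC[C@]2(C)C(=O)OC | intermediate
16 | methyl 8-oxo-15,17-dinorlabd-12-en-19-oate | CC(C)=CC[C@H]1C(=O)CC[C@@H]2[C@]1(C)CCC[C@]2(C)C(=O)OC | intermediate
17 | methyl (12E)-14-hydroxy-8-oxo-15,17-dinorlabd-12-en-19-oate | OC/C(C)=C/C[C@H]1C(=O)CC[C@@H]2[C@]1(C)CCC[C@]2(C)C(=O)OC | intermediate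
18 | methyl (12E)-8,14-dioxo-15,17-dinorlabd-12-en-19-oate | O=C/C(C)=C/C[C@H]1C(=O)CC[C@@H]2[C@]1(C)CCC[C@]2(C)C(=O)OC | intermediate
19 | methyl trans-communate, methyl (12E)-labda-8(17),12,14-trien-19-oate | C=C/C(C)=C/C[C@H]1C(=C)CC[C@@H]2[C@]1(C)CCC[C@]2(C)C(=O)OC | intermediate
20 | (−)-β-caryophyllene, (1R,4E,9S)-4,11,11-trimethyl-8-methylidenebicyclo[7.2.0]undec-4-ene | C/C1=C\CCC(=C)[C@H]2CC(C)(C)[C@@H]2CC1 | starting material
21 | allylpotassium of 20, metalated at the C4′ methyl, trans ring olefin retained | [K+].[CH2-]/C1=C\CCC(=C)[C@H]2CC(C)(C)[C@@H]2CC1 | intermediate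
22 | dimethyl allylboronate of 20 at the C4′ methyl carbon, trans ring olefin | COB(OC)C/C1=C\CCC(=C)[C@H]2CC(C)(C)[C@@H]2CC1 | intermediate
23 | [(1R,4Z,9S)-11,11-dimethyl-8-methylidenebicyclo[7.2.0]undec-4-en-4-yl]methanol (ring olefin trans) | OC/C1=C\CCC(=C)[C@H]2CC(C)(C)[C@@H]2CC1 | intermediate
24 | (1R,4Z,9S)-11,11-dimethyl-8-methylidenebicyclo[7.2.0]undec-4-ene-4-carbaldehyde (ring olefin trans) | O=C/C1=C\CCC(=C)[C@H]2CC(C)(C)[C@@H]2CC1 | intermediate
25 | Diels–Alder adduct: C19 methyl ester, C4′ carbaldehyde | C=C1CC[C@H]2CC=C(C)[C@@H](C[C@H]3C(=C)CC[C@@H]4[C@]3(C)CCC[C@]4(C)C(=O)OC)[C@]2(C=O)CC[C@@H]2[C@@H]1CC2(C)C | intermediate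
26 | C19 methyl ester, C4′ carboxylic acid | C=C1CC[C@H]2CC=C(C)[C@@H](C[C@H]3C(=C)CC[C@@H]4[C@]3(C)CCC[C@]4(C)C(=O)OC)[C@]2(C(=O)O)CC[C@@H]2[C@@H]1CC2(C)C | intermediate
27 | CNP0330729.1 (diacid) | C=C1CC[C@H]2CC=C(C)[C@@H](C[C@H]3C(=C)CC[C@@H]4[C@]3(C)CCC[C@]4(C)C(=O)O)[C@]2(C(=O)O)CC[C@@H]2[C@@H]1CC2(C)C | target

**Totals.** 17 steps in all. The longest linear sequence is 13 steps (steps 1–5, 8–12, 15–17, from but-3-yn-1-ol).

**Steps most likely to fail**

1. Step 9 (key cycloaddition). The cyclisation may run largely through the folded syn (ester-endo) transition state and give the cis-fused decalin. It may also be slow enough that epimerisation at C9 or diene isomerisation erodes the stereochemical relay. The fallback removes the endo/exo question and sets out from thioester 9. Methyl 5-bromopent-2-ynoate F1 (from commercial 4-bromobut-1-yne, LDA, ClCO2Me) is converted into its zinc reagent F2 and coupled with 9 (PdCl2(PPh3)2) to give the dienynone F3. Its intramolecular Diels–Alder reaction (toluene, 160 °C) still forms C3–C4 and C5–C10 and gives the cyclohexa-1,4-diene keto ester F4, in which only C10 has to be controlled. Reductive methylation (Li, NH3, t-BuOH; then MeI) protonates C5 axially and methylates the C4 ester enolate from the α face, while the ketone is reduced, giving hydroxy ester F5. Dess–Martin oxidation of F5 comes back to the route at compound 15.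

2. Step 13 (allylic metalation). Deprotonation may occur at C7′ next to the exocyclic methylene instead of the C4′ methyl, or the allylpotassium may relax by torsional isomerisation to the less strained ring-cis form. The fallback sets out from 20. SeO2/t-BuOOH allylic oxidation, which by its ene/[2,3] course is expected to deliver the ring-cis hydroxymethyl isomer F6, is followed by sensitised photoisomerisation (methyl benzoate, 254 nm, flow through AgNO3 on silica, release with aqueous NH3). This comes back to the route at compound 23.

3. Step 15 (intermolecular cycloaddition). The thermal reaction between a trisubstituted enal and a trisubstituted diene terminus may be too slow, so that isomerisation of the strained enal or diene dimerisation competes, or it may show poor facial or regiochemical discrimination. The fallback is an ionic (Gassman-type) Diels–Alder reaction and sets out from 24. The aldehyde is converted into its 1,3-dioxolane F7 (1,2-bis(trimethylsilyloxy)ethane, TMSOTf cat., −78 °C). Ionisation of F7 with TMSOTf in CH2Cl2 at −78 °C gives a vinyl oxocarbenium dienophile that adds 19 with the same ortho/endo sense to give the acetal adduct F8. Mild hydrolysis (PPTS, wet acetone) comes back to the route at compound 25.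

**Further compounds**

F1 | step 9 | methyl 5-bromopent-2-ynoate | COC(=O)C#CCCBr
F2 | step 9 | (5-methoxy-5-oxopent-3-yn-1-yl)zinc bromide | COC(=O)C#CCC[Zn]Br
F3 | step 9 | methyl (7R,8E)-8-methyl-7-(3-methylbut-2-en-1-yl)-6-oxoundeca-8,10-dien-2-ynoate | CC(C)=CC[C@H](/C(C)=C/C=C)C(=O)CCC#CC(=O)OC
F4 | step 9 | methyl 8-oxo-15,17,18-trinorlabda-1,4,12-trien-19-oate (9α-H, 10β-CH3) | CC(C)=CC[C@H]1C(=O)CCC2=C(C(=O)OC)CC=C[C@]12C
F5 | step 9 | methyl 8α-hydroxy-15,17-dinorlabda-1,12-dien-19-oate | CC(C)=CC[C@H]1[C@H](O)CC[C@@H]2[C@]1(C)C=CC[C@]2(C)C(=O)OC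
F6 | step 13 | [(1R,4E,9S)-11,11-dimethyl-8-methylidenebicyclo[7.2.0]undec-4-en-4-yl]methanol (ring olefin cis) | OC/C1=C/CCC(=C)[C@H]2CC(C)(C)[C@@H]2CC1
F7 | step 15 | 2-[(1R,4Z,9S)-11,11-dimethyl-8-methylidenebicyclo[7.2.0]undec-4-en-4-yl]-1,3-dioxolane | O3CCOC3/C1=C\CCC(=C)[C@H]2CC(C)(C)[C@@H]2CC1
F8 | step 15 | ethylene acetal of adduct 25 | C=C1CC[C@H]2CC=C(C)[C@@H](C[C@H]3C(=C)CC[C@@H]4[C@]3(C)CCC[C@]4(C)C(=O)OC)[C@]2(C3OCCO3)CC[C@@H]2[C@@H]1CC2(C)C
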